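The data come from a simulation for substances that don't exist; scatter was added.

Does more scavenger bring more of the electrophile to reaction in these flasks? I want that answer by hand before any integration, so I look for what stays nearly constant.

| flask | electrophile | nucleophile | protic impurity | scavenger | remark | time |
|---|---|---|---|---|---|---|
| alder | 0.093 M | 0.062 M | 0.031 M | 0.062 M | run made earlier |  |
| Saturday's | 0.062 M | 0.0620 M | 0.0310 M | 0.250 M |  | 2.0 d |
| Wednesday's | 0.062 M | 0.0620 M | 0.0310 M | 0.0620 M |  | 2.0 d |
| Monday's | 0.062 M | 0.0620 M | 0.0310 M | 0.120 M |  | 2.0 d |

alder run (percent of the electrophile charged)

| time / h | electrophile / % | product / % |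
|---|---|---|
| 8.00 | 57 | 28 |
| 15.0 | 46 | 32 |
| 20.0 | 39 | 31 |
| 30.0 | 37 | 35 |

(scatter of a reading: 1.5 percentage points)

- for acid set free the idle adduct is counted in
- steps under discussion: acid set free + scavenger -> scavenged by-product; electrophile + acid set free <-> idle adduct; electrophile + protic impurity -> quenched substrate; nucleophile + acid set free <-> protonated nucleophile; electrophile + nucleophile <-> acid set free + product
- no earlier run changes the charge of scavenger; that part of a forecast is a guess

1. part of the electrophile that has reacted at the end, Saturday's
2. part of the electrophile that has reacted at the end, Wednesday's
3. part of the electrophile that has reacted at the end, Monday's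
4. what raising the concentration of scavenger from its lowest to its highest value here does to the part of the electrophile that has reacted (changes below 5 percentage points count as none) (it rises / it falls / no change)

In the alder run the product climbs from 28 % to 35 % of the electrophile between 8.00 h and 30.0 h, ending at about half of the nucleophile charged. I read this as each product costing two nucleophiles: one reacts, and one holds the acid set free as protonated nucleophile, the resting state of that acid. So, as a simplification of my own, I freeze the product from the start of the new flasks at a plateau of 0.0310 M, half the charged nucleophile.

I turn the electrophile first. In my reckoning, going from 0.093 M to 0.062 M leaves this plateau in place but lifts it to 50.0 % of the electrophile. Beyond the plateau, I let electrophile and protic impurity fall together by quenching, and the new flasks have equal amounts for that, 0.0310 M against 0.0310 M.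

Time comes next. If I read the remainder of the alder balance as quenched substrate, about 0.00496 M of impurity is left at 30.0 h, and the second-order law for unequal amounts, started from the electrophile above the plateau, then gives a quenching constant k of 1.34 L mol⁻¹ h⁻¹, a reading that carries the scatter. With equal amounts, the reciprocal of the amount x of electrophile grows steadily at rate k from the reciprocal of 0.0310 M. At 2.0 d that gives x = 0.0104 M, so I reckon that 83.3 % has reacted.

The scavenger comes last, and here I guess. No earlier run changes it, and the product's drift in the readings after 15.0 h is 3 percentage points against a scatter of 1.5 points. My guess is that it leaves the plateau standing, and so I commit to 83.3 % in all three flasks.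

The forecast parts from this with 78 % for Wednesday's, 82 % for Monday's and 90 % for Saturday's, and its answer on raising the scavenger is "it rises", on the guess that “more scavenger frees nucleophile”.

The flasks give 84.7 % on Wednesday's, 84.8 % on Monday's and 84.9 % on Saturday's: no change, a change of 0.2 points.

    acid set free + scavenger → scavenged by-product (k = 3.80 L mol⁻¹ h⁻¹)
    electrophile + acid set free ⇌ idle adduct, settled at all times (K = 570 L mol⁻¹)
    electrophile + protic impurity → quenched substrate (k = 1.30 L mol⁻¹ h⁻¹)
    nucleophile + acid set free ⇌ protonated nucleophile, settled at all times (K = 84000 L mol⁻¹)
    electrophile + nucleophile ⇌ acid set free + product (K = 0.530, k = 1.60 L mol⁻¹ h⁻¹)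

Saturday's has made 0.00186 M of scavenged by-product at 2.00 d, far less than the plateau, and its product stands at 48.5 % of the electrophile. With 0.037 M of nucleophile in a flask otherwise like Wednesday's, the plateau falls to 29.8 % of the electrophile, and that flask holds 30.4 % of product at 2.00 d.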